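The route rests on disconnecting the bond between the ketone carbonyl carbon and the benzylic methine of the 3-hydroxy-1-oxopropan-2-yl side chain, which sits ortho to the phenol on the guaiacyl ring of the lactone C4 benzyl group. The methine and its CH2OH carbon are treated as a former vinyl group on that ring: a copper-catalysed enantioselective borylacylation of vinyl arene 12 with aroyl chloride 14 forms the C(=O)–CH bond, sets the (S) methine and puts boron on the terminal carbon, which is oxidised in the same flask to CH2OH. The precursor 12 is a 5-vinyl matairesinol dibenzyl ether, built from 5-bromovanillin by Stobbe condensation, asymmetric hydrogenation, lactone alkylation and Suzuki vinylation.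

Key step: step 9

Assumption: the ligand enantiomers named in steps 3 and 9 are those expected to give the (R)-acid 5 and the (S)-ketone 16; each sense is to be confirmed on a model substrate, and the mirror-image ligand is used if it proves opposite.

Step 1
Reactants: 1 5-bromovanillin
Product: 2 4-(benzyloxy)-3-bromo-5-methoxybenzaldehyde
Conditions: BnBr, K2CO3, DMF, rt
Reagents that add atoms: benzyl bromide BrCc1ccccc1
Why: Williamson ether synthesis, in which the acidic phenol (ortho bromine, para formyl) is benzylated cleanly on oxygen; no stereocentre is involved.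

Step 2
Reactants: 2 4-(benzyloxy)-3-bromo-5-methoxybenzaldehyde; 3 dimethyl succinate
Product: 4 (E)-4-[4-(benzyloxy)-3-bromo-5-methoxyphenyl]-3-(methoxycarbonyl)but-3-enoic acid
Conditions: NaOMe, MeOH, reflux; then aq. HCl
Reagents that add atoms: none
Why: Stobbe condensation, in which the succinate enolate adds to the aldehyde, the alkoxide lactonises to a paraconate and irreversible ring opening gives the (E)-arylidene half-ester with the conjugated ester kept and the remote carboxylic acid free.

Step 3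
Reactants: 4 (E)-arylidenesuccinic half-ester
Product: 5 (3R)-4-[4-(benzyloxy)-3-bromo-5-methoxyphenyl]-3-(methoxycarbonyl)butanoic acid
Conditions: H2 (1–5 atm), [Rh(cod)Cl]2 / (4S,5S)-MOD-DIOP (cat.), Et3N, MeOH, 30 °C
Reagents that add atoms: none
Why: Rh-catalysed asymmetric hydrogenation of an itaconate-type half-ester, in which carboxylate and alkene chelate rhodium so that the chiral bisphosphine selects the alkene face and sets the (R) centre, while aryl bromide and benzyl ether are inert to the homogeneous catalyst.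

Step 4
Reactants: 5 (R)-half-ester
Product: 7 (4R)-4-[4-(benzyloxy)-3-bromo-5-methoxybenzyl]dihydrofuran-2(3H)-one, via hydroxy acid 6 (not isolated)
Conditions: KOH, EtOH; CaCl2/NaBH4 [Ca(BH4)2], EtOH, −10 °C to rt; then 2 M HCl, rt
Reagents that add atoms: none
Why: Chemoselective ester reduction and lactonisation, in which calcium borohydride reduces the methyl ester but not the carboxylate and acidification closes the γ-hydroxy acid to the γ-butyrolactone without touching the stereocentre.

Step 5
Reactants: 8 4-(benzyloxy)-3-methoxybenzyl alcohol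
Product: 9 4-(benzyloxy)-3-methoxybenzyl bromide
Conditions: PBr3, CH2Cl2, 0 °C
Reagents that add atoms: phosphorus tribromide BrP(Br)Br
Why: Substitution of an electron-rich benzylic alcohol by bromide via the bromophosphite, under which the aryl benzyl ether is stable.

Step 6
Reactants: 7 (4R)-lactone; 9 4-(benzyloxy)-3-methoxybenzyl bromide
Product: 11 (3R,4R)-3-[4-(benzyloxy)-3-methoxybenzyl]-4-[4-(benzyloxy)-3-bromo-5-methoxybenzyl]dihydrofuran-2(3H)-one, via lithium enolate 10 (not isolated)
Conditions: LiHMDS, THF, −78 °C; then 9, DMPU, −78 to −40 °C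
Reagents that add atoms: lithium bis(trimethylsilyl)amide [Li+].C[Si](C)(C)[N-][Si](C)(C)C (lithium of intermediate 10 only)
Why: Lactone enolate alkylation, in which the benzylic bromide attacks the enolate face anti to the C4 arylmethyl group, setting C3 as (R) and giving the trans-3,4-disubstituted lactone; the amide base does not exchange the aryl bromide.

Step 7
Reactants: 11 trans-lactone aryl bromide
Product: 12 (3R,4R)-3-[4-(benzyloxy)-3-methoxybenzyl]-4-[4-(benzyloxy)-3-methoxy-5-vinylbenzyl]dihydrofuran-2(3H)-one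
Conditions: vinylboronic acid pinacol ester, Pd(dppf)Cl2 (cat.), K3PO4, dioxane/H2O, 80 °C; work-up at pH 3
Reagents that add atoms: 4,4,5,5-tetramethyl-2-vinyl-1,3,2-dioxaborolane C=CB1OC(C)(C)C(C)(C)O1
Why: Suzuki–Miyaura coupling of the aryl bromide with a vinylboronate; the base cannot erode the thermodynamically preferred trans lactone, and the acidic work-up recloses any lactone opened by hydrolysis.

Step 8
Reactants: 13 4-(benzyloxy)-3-methoxybenzoic acid
Product: 14 4-(benzyloxy)-3-methoxybenzoyl chloride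
Conditions: (COCl)2, DMF (cat.), CH2Cl2, 0 °C to rt; used crude
Reagents that add atoms: oxalyl chloride ClC(=O)C(=O)Cl
Why: Acid chloride formation through the Vilsmeier-type chloroiminium catalyst, with only gaseous co-products, so that crude 14 can be used directly.

Step 9
Reactants: 12 vinyl arene; 14 4-(benzyloxy)-3-methoxybenzoyl chloride
Product: 16 (3R,4R)-3-[4-(benzyloxy)-3-methoxybenzyl]-4-{4-(benzyloxy)-3-[(2S)-1-[4-(benzyloxy)-3-methoxyphenyl]-3-hydroxy-1-oxopropan-2-yl]-5-methoxybenzyl}dihydrofuran-2(3H)-one, via boryl ketone 15 (not isolated)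
Conditions: CuCl (10 mol %), (R,R)-Ph-BPE (11 mol %), NaOtBu, B2pin2, THF, 0 °C to rt, slow addition of 14; then NaBO3·4H2O, THF/pH 7 phosphate buffer, 0 °C
Reagents that add atoms: bis(pinacolato)diboron CC1(C)OB(OC1(C)C)B1OC(C)(C)C(C)(C)O1 (boron of intermediate 15); sodium perborate [Na+].[Na+].O[B-]1(O)OO[B-](O)(O)OO1 (hydroxyl oxygen of 16)
Why: LCu–Bpin, formed from LCuOtBu and B2pin2, adds syn across the vinyl group with copper on the benzylic carbon and boron on the terminal carbon, and the benzylic copper species is acylated by 14 with retention, which forms the ketone C(=O)–CH bond and returns LCuCl; the closest known reaction type is the Cu-catalysed borylacylation of vinyl arenes with acid chlorides. No ring is closed. The methine stereocentre is set in the borylcupration, where the C2-symmetric bisphosphine on copper selects the alkene face; the lactone stereocentres are remote, so the outcome should be catalyst-controlled. The step needs regioselectivity (copper at the aryl-stabilised benzylic position), chemoselectivity for the styrene over the lactone and its C3–H (the alkoxide is tied up as the diboron ate complex, and 14 is added slowly) and survival of the base-labile α-aryl ketone centre (low temperature and a buffered oxidation). The perborate then converts the primary C–B bond into C–OH without touching the methine, whose descriptor changes from (R) in 15 to (S) in 16 only through the priority rules.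

Step 10
Reactants: 16 tris(benzyl ether) hydroxy ketone
Product: 17 (3R,4R)-3-(4-hydroxy-3-methoxybenzyl)-4-{4-hydroxy-3-[(2S)-3-hydroxy-1-(4-hydroxy-3-methoxyphenyl)-1-oxopropan-2-yl]-5-methoxybenzyl}dihydrofuran-2(3H)-one
Conditions: H2 (1 atm), 10 % Pd/C, EtOAc, rt, stopped at full debenzylation
Reagents that add atoms: none
Why: Hydrogenolysis of the three aryl benzyl ethers over palladium under neutral, aprotic conditions, which should leave the deactivated para-oxygenated aryl ketone, the lactone and the acid- and base-labile α-aryl-β-hydroxy ketone centre untouched.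

Compound list
1 | 5-bromovanillin (3-bromo-4-hydroxy-5-methoxybenzaldehyde) | COc1cc(C=O)cc(Br)c1O | starting material
2 | 4-(benzyloxy)-3-bromo-5-methoxybenzaldehyde | COc1cc(C=O)cc(Br)c1OCc1ccccc1 | intermediate
3 | dimethyl succinate | COC(=O)CCC(=O)OC | starting material
4 | (E)-4-[4-(benzyloxy)-3-bromo-5-methoxyphenyl]-3-(methoxycarbonyl)but-3-enoic acid | COC(=O)/C(CC(=O)O)=C/c1cc(OC)c(OCc2ccccc2)c(Br)c1 | intermediate
5 | (3R)-4-[4-(benzyloxy)-3-bromo-5-methoxyphenyl]-3-(methoxycarbonyl)butanoic acid | COC(=O)[C@@H](CC(=O)O)Cc1cc(OC)c(OCc2ccccc2)c(Br)c1 | intermediate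
6 | (3R)-4-[4-(benzyloxy)-3-bromo-5-methoxyphenyl]-3-(hydroxymethyl)butanoic acid | OC[C@@H](CC(=O)O)Cc1cc(OC)c(OCc2ccccc2)c(Br)c1 | intermediate
7 | (4R)-4-[4-(benzyloxy)-3-bromo-5-methoxybenzyl]dihydrofuran-2(3H)-one | O=C1C[C@@H](Cc2cc(OC)c(OCc3ccccc3)c(Br)c2)CO1 | intermediate
8 | 4-(benzyloxy)-3-methoxybenzyl alcohol | COc1cc(CO)ccc1OCc1ccccc1 | starting material
9 | 4-(benzyloxy)-3-methoxybenzyl bromide | COc1cc(CBr)ccc1OCc1ccccc1 | intermediate
10 | lithium (4R)-4-[4-(benzyloxy)-3-bromo-5-methoxybenzyl]-4,5-dihydrofuran-2-olate (enolate of 7) | [Li+].[O-]C1=C[C@@H](Cc2cc(OC)c(OCc3ccccc3)c(Br)c2)CO1 | intermediate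
11 | (3R,4R)-3-[4-(benzyloxy)-3-methoxybenzyl]-4-[4-(benzyloxy)-3-bromo-5-methoxybenzyl]dihydrofuran-2(3H)-one | COc1cc(C[C@H]2C(=O)OC[C@@H]2Cc2cc(OC)c(OCc3ccccc3)c(Br)c2)ccc1OCc1ccccc1 | intermediate
12 | (3R,4R)-3-[4-(benzyloxy)-3-methoxybenzyl]-4-[4-(benzyloxy)-3-methoxy-5-vinylbenzyl]dihydrofuran-2(3H)-one | COc1cc(C[C@H]2C(=O)OC[C@@H]2Cc2cc(OC)c(OCc3ccccc3)c(C=C)c2)ccc1OCc1ccccc1 | intermediate
13 | 4-(benzyloxy)-3-methoxybenzoic acid | COc1cc(C(=O)O)ccc1OCc1ccccc1 | starting material
14 | 4-(benzyloxy)-3-methoxybenzoyl chloride | COc1cc(C(=O)Cl)ccc1OCc1ccccc1 | intermediate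
15 | (3R,4R)-3-[4-(benzyloxy)-3-methoxybenzyl]-4-{4-(benzyloxy)-3-[(2R)-1-[4-(benzyloxy)-3-methoxyphenyl]-1-oxo-3-(4,4,5,5-tetramethyl-1,3,2-dioxaborolan-2-yl)propan-2-yl]-5-methoxybenzyl}dihydrofuran-2(3H)-one | COc1cc(C[C@H]2C(=O)OC[C@@H]2Cc2cc(OC)c(OCc3ccccc3)c([C@@H](CB3OC(C)(C)C(C)(C)O3)C(=O)c3ccc(OCc4ccccc4)c(OC)c3)c2)ccc1OCc1ccccc1 | intermediate
16 | (3R,4R)-3-[4-(benzyloxy)-3-methoxybenzyl]-4-{4-(benzyloxy)-3-[(2S)-1-[4-(benzyloxy)-3-methoxyphenyl]-3-hydroxy-1-oxopropan-2-yl]-5-methoxybenzyl}dihydrofuran-2(3H)-one | COc1cc(C[C@H]2C(=O)OC[C@@H]2Cc2cc(OC)c(OCc3ccccc3)c([C@@H](CO)C(=O)c3ccc(OCc4ccccc4)c(OC)c3)c2)ccc1OCc1ccccc1 | intermediate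
17 | (3R,4R)-3-(4-hydroxy-3-methoxybenzyl)-4-{4-hydroxy-3-[(2S)-3-hydroxy-1-(4-hydroxy-3-methoxyphenyl)-1-oxopropan-2-yl]-5-methoxybenzyl}dihydrofuran-2(3H)-one | COc1cc(C[C@H]2C(=O)OC[C@@H]2Cc2cc(OC)c(O)c([C@@H](CO)C(=O)c3ccc(O)c(OC)c3)c2)ccc1O | target

Total step count: 10. Longest linear sequence: 8 steps (1, 2, 3, 4, 6, 7, 9, 10); steps 5 and 8 prepare the two side fragments.

Steps most likely to fail

Step 9. The face selection in the borylcupration may be weak on this ortho-alkoxy styrene. The benzylic copper species may be protonated instead of acylated (net hydroboration). The alkoxide may epimerise the new methine or acylate the lactone at C3. The fallback sets out from 12 and comes back at 16, forming the same bond by a nickel-catalysed enantioconvergent reductive acyl cross-coupling. Dihydroxylation of 12 (OsO4 cat., NMO) should give diol F1 as both carbinol epimers. TBSCl/imidazole should silylate the primary hydroxyl to give silyl ether F2. SOCl2/pyridine should convert the benzylic alcohol into benzylic chloride F3, used crude as the epimer mixture. Coupling of F3 with 14 (NiCl2·dme, chiral bis(oxazoline), Mn, DMA/THF, 3 Å MS) should give ketone silyl ether F4, both chloride epimers converging through the benzylic radical under ligand control. HF·pyridine then removes the silyl group to give 16.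

Step 10. Hydrogenation may go on to reduce the aryl ketone, or the product may epimerise or cyclodehydrate towards a benzofuran on the catalyst. The fallback sets out from 16 and comes back at 17: a non-reductive Lewis-acid debenzylation with BCl3 and pentamethylbenzene as cation scavenger in CH2Cl2 at −78 °C, quenched with methanol. This fallback makes no new compound (F0).

Step 3. Enantioface discrimination may be insufficient on this hindered arylidene, or the aryl bromide may be hydrodebrominated. The fallback sets out from 2 and comes back at 7, using an Evans auxiliary instead of catalysis. NaBH4 should reduce 2 to benzyl alcohol F5, and PBr3 should give benzyl bromide F6. Mono-tert-butyl succinate is coupled (PivCl, Et3N, LiCl) with (R)-4-benzyloxazolidin-2-one to give succinyl imide F7. Its sodium enolate (NaHMDS, THF, −78 °C) is alkylated with F6 on the face away from the auxiliary benzyl group to give alkylated imide F8. LiBH4 removes the auxiliary reductively to give hydroxy ester F9, and TFA closes it to lactone 7.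

Further compounds
F1 | step 9 | (3R,4R)-3-[4-(benzyloxy)-3-methoxybenzyl]-4-[4-(benzyloxy)-3-(1,2-dihydroxyethyl)-5-methoxybenzyl]dihydrofuran-2(3H)-one (both carbinol epimers) | COc1cc(C[C@H]2C(=O)OC[C@@H]2Cc2cc(OC)c(OCc3ccccc3)c(C(O)CO)c2)ccc1OCc1ccccc1
F2 | step 9 | (3R,4R)-3-[4-(benzyloxy)-3-methoxybenzyl]-4-{4-(benzyloxy)-3-[2-(tert-butyldimethylsilyloxy)-1-hydroxyethyl]-5-methoxybenzyl}dihydrofuran-2(3H)-one (both carbinol epimers) | COc1cc(C[C@H]2C(=O)OC[C@@H]2Cc2cc(OC)c(OCc3ccccc3)c(C(O)CO[Si](C)(C)C(C)(C)C)c2)ccc1OCc1ccccc1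
F3 | step 9 | (3R,4R)-3-[4-(benzyloxy)-3-methoxybenzyl]-4-{4-(benzyloxy)-3-[2-(tert-butyldimethylsilyloxy)-1-chloroethyl]-5-methoxybenzyl}dihydrofuran-2(3H)-one (both chloride epimers) | COc1cc(C[C@H]2C(=O)OC[C@@H]2Cc2cc(OC)c(OCc3ccccc3)c(C(Cl)CO[Si](C)(C)C(C)(C)C)c2)ccc1OCc1ccccc1
F4 | step 9 | (3R,4R)-3-[4-(benzyloxy)-3-methoxybenzyl]-4-{4-(benzyloxy)-3-[(2S)-1-[4-(benzyloxy)-3-methoxyphenyl]-3-(tert-butyldimethylsilyloxy)-1-oxopropan-2-yl]-5-methoxybenzyl}dihydrofuran-2(3H)-one | COc1cc(C[C@H]2C(=O)OC[C@@H]2Cc2cc(OC)c(OCc3ccccc3)c([C@@H](CO[Si](C)(C)C(C)(C)C)C(=O)c3ccc(OCc4ccccc4)c(OC)c3)c2)ccc1OCc1ccccc1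
F0 | step 10 | none | none
F5 | step 3 | [4-(benzyloxy)-3-bromo-5-methoxyphenyl]methanol | COc1cc(CO)cc(Br)c1OCc1ccccc1
F6 | step 3 | 2-(benzyloxy)-1-bromo-5-(bromomethyl)-3-methoxybenzene | COc1cc(CBr)cc(Br)c1OCc1ccccc1
F7 | step 3 | tert-butyl 4-[(4R)-4-benzyl-2-oxo-1,3-oxazolidin-3-yl]-4-oxobutanoate | CC(C)(C)OC(=O)CCC(=O)N1[C@H](Cc2ccccc2)COC1=O
F8 | step 3 | tert-butyl (3R)-4-[(4R)-4-benzyl-2-oxo-1,3-oxazolidin-3-yl]-3-[4-(benzyloxy)-3-bromo-5-methoxybenzyl]-4-oxobutanoate | CC(C)(C)OC(=O)C[C@@H](Cc1cc(OC)c(OCc2ccccc2)c(Br)c1)C(=O)N1[C@H](Cc2ccccc2)COC1=O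
F9 | step 3 | tert-butyl (3R)-4-[4-(benzyloxy)-3-bromo-5-methoxyphenyl]-3-(hydroxymethyl)butanoate | CC(C)(C)OC(=O)C[C@@H](Cc1cc(OC)c(OCc2ccccc2)c(Br)c1)CO
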